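The flask holds 1.6 M of starting material and 1.60 M of reagent, and the ochre run is this same flask followed up to 20.0 min.

- ochre: starting material 1.6 M; reagent 1.6 M; the very flask that is asked about, followed so far
- flask: starting material 1.6 M; reagent 1.60 M; time 1.5 h

ochre run (percent of the starting material charged)

| time / min | starting material / % | target / % |
|---|---|---|
| 2.50 | 0 | 46.7 |
| 6.00 | 0.1 | 70.4 |
| 12.0 | 0.5 | 71.3 |
| 20.0 | 0 | 72.8 |

(readings scatter by 0.5 percentage points)

1. why nothing more happens at 1.5 h, or that something still does (it is still moving / forward and back rates have come level / all of the starting material has reacted / the reagent has run out first)
2. share of the starting material used up at 1.5 h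
3. target at 1.5 h, in percent of the starting material charged

- a reading or a percentage of target counts all its forms, free or not
- the reaction counts as stopped when no species that holds the starting material changes by six tenths of a point or more over the second half of the time
- a reading of starting material is of its free form alone

Take first the main step, starting material to target, which by itself brings target to 100%. The ochre run reads starting material at 0% but target at 72.8% at 20.0 min, so 27.2% of the charge stands in something else, and the reckoning here adds a branch. The ochre run gives 0.234 M⁻¹ for the loss ratio ρ, the material lost per unit of target, divided by the charged concentration of starting material; it is a selectivity factor per unit of concentration. The reckoning here watches the concentration of starting material. With a main step first order in it, a branch first order in it holds lost over target level at any charge, whereas a branch taking two molecules of it raises that ratio roughly with the charge, which keeps ρ roughly constant and makes the target fraction roughly one over one plus ρ times the charge. A single charge cannot separate these two cases, but this flask has the charge of the ochre run.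

Last come unseen forms between the two ends. At 2.50 min starting material reads 0%, yet 26 percentage points of later target is still missing, and the reckoning here takes these forms to shift the arrival of target, not its end value. With 1.5 h later than the last ochre reading at 20.0 min, the reckoning here takes that reading as the end of this flask and commits to 100% used up and target at 72.8%, with reading scatter 0.5 points.

The forecast says that all of the starting material has reacted, with 100% used up and target at 73.5%: “Nothing further should happen because the starting material is spent.” The flask shows that all of the starting material has reacted, with 100% used up and target at 72.5%.

    starting material → intermediate A (k = 0.0709 s⁻¹)
    intermediate A → intermediate B (k = 0.0193 s⁻¹)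
    intermediate B → intermediate C (k = 0.0178 s⁻¹)
    reagent + intermediate A ⇌ intermediate D (K = 0.154 M⁻¹, k = 0.0120 M⁻¹ s⁻¹)
    intermediate C → intermediate E (k = 1.54 s⁻¹)
    intermediate E → target (k = 0.173 s⁻¹)
    2 starting material → homo dimer (k = 0.0187 M⁻¹ s⁻¹)
    starting material + target ⇌ idle adduct, settled at all times (K = 0.300 M⁻¹)
    crystals ⇌ target, rate k9*(cs9 - [target]) while solid is left; crystals form when [target] > cs9 (solubility = 0.170 M, k = 6.69 s⁻¹)

In the flask, starting material split between intermediate A and homo dimer, its use by the first step standing at 1.3 times its use by the second just after the start, with a half-life of 0.16 min by the step to intermediate A alone. Intermediate A then passed on to intermediate B, that turnover half done by 0.938 min, and at 0.150 h target stood at 72.4%, homo dimer at 27.5% and reagent at >99.9%. The end value of the flask puts ρ at 0.237 M⁻¹. For the neighbour flask charged with 0.96 M, the ochre ρ gives target at 81.7%, and that flask ends at 80.9%, with homo dimer at 19.1%.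

The earlier runs and the new flask stem from a simulated flask on assumed constants; scatter was added.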